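The route rests on removing C3 from the γ-pyranone (ring C): what is left of O1, C2, C4, C4a and C8a is a benzofuran-3-one fused to the fully substituted ring A. In the forward direction, dibromocarbene is inserted between C2 and C4 of the derived silyl enol ether. This one operation forms the C2–C3 and C3–C4 bonds, enlarges the furan to the pyranone and leaves bromine on C3 as the handle for the 4-methoxybenzyl group. The feature exploited is the O1–C2=C3–C4=O vinylogous ester of ring C, whose α-carbon C3 carries the benzyl group. The precursor is a 3,6-bis(silyloxy)-4-methoxy-5-methylbenzofuran-7-carbaldehyde.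

Key step: step 6

Remark: PhHgCBr3 (toxic organomercurial, closed handling) is taken as purchasable, otherwise it is made from PhHgCl, CHBr3 and KOtBu. The benzylzinc reagent is generated in the flask. All isolated compounds are achiral.

Step 1
Reactants: 1 2-methylphloroglucinol
Product: 3 2,4,6-trihydroxy-3-methylbenzaldehyde, via aryliminium chloride 2 (not isolated)
Conditions: POCl3 (1.1 equiv), DMF (1.2 equiv), EtOAc, 0 °C to rt; then H2O, 60 °C
Reagents that add atoms: N,N-dimethylformamide, CN(C)C=O (formyl carbon); water, O (carbonyl oxygen)
Why: Vilsmeier–Haack formylation, in which the chloroiminium ion attacks one of the two equivalent free ring carbons of the strongly activated triol, the deactivating iminium group holds the reaction at the mono stage, and hydrolysis of the salt should give the aldehyde.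

Step 2
Reactants: 3 2,4,6-trihydroxy-3-methylbenzaldehyde
Product: 4 2,6-dihydroxy-4-methoxy-3-methylbenzaldehyde
Conditions: MeI (1.05 equiv), Li2CO3 (1.1 equiv), DMF, 40 °C
Reagents that add atoms: iodomethane, CI
Why: Site-selective Williamson etherification, since the hydroxyl para to the formyl group is the most acidic and the only one not held in a hydrogen bond or lithium chelate with the carbonyl, so one equivalent of MeI with a weak base should alkylate it first.

Step 3
Reactants: 4 2,6-dihydroxy-4-methoxy-3-methylbenzaldehyde; 5 chloroacetyl chloride
Product: 6 3-(2-chloroacetyl)-2,6-dihydroxy-4-methoxy-5-methylbenzaldehyde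
Conditions: ClCH2COCl (1.2 equiv), AlCl3 (3 equiv), CH2Cl2–MeNO2, 0 °C to rt; then ice, aq. HCl
Reagents that add atoms: chloroacetyl chloride (5), ClCC(=O)Cl
Why: Friedel–Crafts acylation at the single unsubstituted ring carbon, which is ortho or para to all three oxygen donors; haloacetylation of free hydroxybenzaldehydes with AlCl3 is established, and the low temperature should protect the methyl ether next to the new ketone from Lewis-acid cleavage.

Step 4
Reactants: 6 3-(2-chloroacetyl)-2,6-dihydroxy-4-methoxy-5-methylbenzaldehyde
Product: 7 6-hydroxy-4-methoxy-5-methyl-3-oxo-2,3-dihydro-1-benzofuran-7-carbaldehyde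
Conditions: NaOAc (3 equiv), MeOH, reflux
Reagents that add atoms: none
Why: Intramolecular Williamson etherification (5-exo-tet SN2), in which the only hydroxyl ortho to the chloroacetyl group (the other ortho position bears the methoxy group) is flanked by two carbonyls and therefore acidic enough for acetate, while the phenoxide-deactivated aldehyde should not condense with the new active methylene.

Step 5
Reactants: 7 6-hydroxy-4-methoxy-5-methyl-3-oxo-2,3-dihydro-1-benzofuran-7-carbaldehyde
Product: 8 3,6-bis[(tert-butyldimethylsilyl)oxy]-4-methoxy-5-methyl-1-benzofuran-7-carbaldehyde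
Conditions: TBSOTf (2.5 equiv), Et3N (4 equiv), CH2Cl2, −78 to 0 °C; cold aq. NaHCO3; Et3N-deactivated silica
Reagents that add atoms: tert-butyldimethylsilyl trifluoromethanesulfonate, CC(C)(C)[Si](C)(C)OS(=O)(=O)C(F)(F)F
Why: Silyl triflate–amine silylation, which converts the phenol into its silyl ether and the ketone, whose enol is an aromatic 3-hydroxybenzofuran, into the silyl enol ether; excess amine at low temperature keeps free silyl triflate low, so the hindered aldehyde should not enter Mukaiyama-type aldol chemistry.

Step 6
Reactants: 8 3,6-bis[(tert-butyldimethylsilyl)oxy]-4-methoxy-5-methyl-1-benzofuran-7-carbaldehyde; 9 phenyl(tribromomethyl)mercury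
Product: 12 3-bromo-7-[(tert-butyldimethylsilyl)oxy]-5-methoxy-6-methyl-4-oxo-4H-chromene-8-carbaldehyde, via dibromocyclopropane adduct 10 (not isolated), via 4-silyloxychromenylium bromide 11 (not isolated)
Conditions: PhHgCBr3 (1.3 equiv), PhH, 80 °C, N2, dark; filter off PhHgBr
Reagents that add atoms: phenyl(tribromomethyl)mercury (9), BrC(Br)(Br)[Hg]c1ccccc1 (C3 and its bromine)
Why: Proposed new method: thermolysis of PhHgCBr3 releases dibromocarbene without base, and this electrophilic singlet carbene should add in a concerted [2+1] fashion to the C2=C3 silyl enol ether bond of 8 to give the cis-fused gem-dibromocyclopropane 10. Departure of the endo bromide is coupled to disrotatory two-electron electrocyclic cleavage of the former C2–C3 bond, pushed by the lone pairs of O1 and the silyloxy oxygen, which gives the aromatic chromenylium ion 11; bromide then takes the silyl group from the oxygen on C4 and the C4 carbonyl appears. The closest known reaction types are the dihalocarbene ring expansion of cyclic silyl enol ethers to 2-halo enones and the dihalocarbene expansions of benzofurans and indoles to 3-halochromenes and 3-haloquinolines, and the new element is their merger on a 3-silyloxybenzofuran. Ring C is formed by one-carbon ring enlargement and not by cyclisation: a three-membered ring is closed by cycloaddition and its internal bond is then broken, so the furan becomes the six-membered pyranone with new C2–C3 and C3–C4 bonds. No stereocentre remains, since the two cis-related centres of 10 become sp2 on opening. The step needs chemoselectivity for C2=C3 over the aldehyde and ring A, and the substrate secures it because the silyloxy and O1 donors make that bond the most electron-rich π bond, ring A has no free position, and the aldehyde is flanked on both sides and meets no base or trihalomethyl anion.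

Step 7
Reactants: 12 3-bromo-7-[(tert-butyldimethylsilyl)oxy]-5-methoxy-6-methyl-4-oxo-4H-chromene-8-carbaldehyde; 13 4-methoxybenzyl chloride
Product: 15 7-[(tert-butyldimethylsilyl)oxy]-5-methoxy-3-[(4-methoxyphenyl)methyl]-6-methyl-4-oxo-4H-chromene-8-carbaldehyde, via 4-methoxybenzylzinc chloride 14 (not isolated)
Conditions: 13, Zn dust, LiCl, THF, 25 °C; then 12 (zinc reagent 1.2 equiv, slow addition), Pd(OAc)2 (2 mol %), SPhos (4 mol %), THF, 25 °C
Reagents that add atoms: 4-methoxybenzyl chloride (13), COc1ccc(CCl)cc1
Why: Negishi cross-coupling, in which zerovalent palladium formed from Pd(OAc)2 and SPhos inserts into the C3–Br bond of the α-bromo enone, the benzylic zinc chloride (from LiCl-assisted zinc insertion) transmetalates and reductive elimination forms the C3–CH2 bond at room temperature, which should outpace uncatalysed addition to the doubly ortho-substituted aldehyde.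

Step 8
Reactants: 15 7-[(tert-butyldimethylsilyl)oxy]-5-methoxy-3-[(4-methoxyphenyl)methyl]-6-methyl-4-oxo-4H-chromene-8-carbaldehyde
Product: 16 7-hydroxy-5-methoxy-3-[(4-methoxyphenyl)methyl]-6-methyl-4-oxo-4H-chromene-8-carbaldehyde
Conditions: TBAF (1.1 equiv), AcOH (1.2 equiv), THF, 0 °C
Reagents that add atoms: none
Why: Fluoride-induced cleavage of an aryl silyl ether, made especially easy by the ortho formyl group that stabilises the phenoxide, with acetic acid buffering so that the pyranone is not opened by base.

Compound list
1 | 2-methylphloroglucinol (2-methylbenzene-1,3,5-triol) | Cc1c(O)cc(O)cc1O | starting material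
2 | dimethyl[(2,4,6-trihydroxy-3-methylphenyl)methylidene]ammonium chloride | C[N+](C)=Cc1c(O)cc(O)c(C)c1O.[Cl-] | intermediate
3 | 2,4,6-trihydroxy-3-methylbenzaldehyde | O=Cc1c(O)cc(O)c(C)c1O | intermediate
4 | 2,6-dihydroxy-4-methoxy-3-methylbenzaldehyde | O=Cc1c(O)cc(OC)c(C)c1O | intermediate
5 | chloroacetyl chloride | ClCC(=O)Cl | starting material
6 | 3-(2-chloroacetyl)-2,6-dihydroxy-4-methoxy-5-methylbenzaldehyde | O=Cc1c(O)c(C(=O)CCl)c(OC)c(C)c1O | intermediate
7 | 6-hydroxy-4-methoxy-5-methyl-3-oxo-2,3-dihydro-1-benzofuran-7-carbaldehyde | O=C1COc2c(C=O)c(O)c(C)c(OC)c12 | intermediate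
8 | 3,6-bis[(tert-butyldimethylsilyl)oxy]-4-methoxy-5-methyl-1-benzofuran-7-carbaldehyde | CC(C)(C)[Si](C)(C)Oc1coc2c(C=O)c(O[Si](C)(C)C(C)(C)C)c(C)c(OC)c12 | intermediate
9 | phenyl(tribromomethyl)mercury | BrC(Br)(Br)[Hg]c1ccccc1 | starting material
10 | 1,1-dibromo-4,6b-bis[(tert-butyldimethylsilyl)oxy]-6-methoxy-5-methyl-1a,6b-dihydro-1H-cyclopropa[b][1]benzofuran-3-carbaldehyde (cis ring fusion, racemic, one enantiomer drawn) | CC(C)(C)[Si](C)(C)O[C@@]12C(Br)(Br)[C@@H]1Oc1c(C=O)c(O[Si](C)(C)C(C)(C)C)c(C)c(OC)c12 | intermediate
11 | 3-bromo-4,7-bis[(tert-butyldimethylsilyl)oxy]-8-formyl-5-methoxy-6-methylchromenylium bromide | CC(C)(C)[Si](C)(C)Oc1c(Br)c[o+]c2c(C=O)c(O[Si](C)(C)C(C)(C)C)c(C)c(OC)c12.[Br-] | intermediate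
12 | 3-bromo-7-[(tert-butyldimethylsilyl)oxy]-5-methoxy-6-methyl-4-oxo-4H-chromene-8-carbaldehyde | Brc1coc2c(C=O)c(O[Si](C)(C)C(C)(C)C)c(C)c(OC)c2c1=O | intermediate
13 | 4-methoxybenzyl chloride | COc1ccc(CCl)cc1 | starting material
14 | 4-methoxybenzylzinc chloride (THF solution) | COc1ccc(C[Zn]Cl)cc1 | intermediate
15 | 7-[(tert-butyldimethylsilyl)oxy]-5-methoxy-3-[(4-methoxyphenyl)methyl]-6-methyl-4-oxo-4H-chromene-8-carbaldehyde | COc1ccc(Cc2coc3c(C=O)c(O[Si](C)(C)C(C)(C)C)c(C)c(OC)c3c2=O)cc1 | intermediate
16 | 7-hydroxy-5-methoxy-3-[(4-methoxyphenyl)methyl]-6-methyl-4-oxo-4H-chromene-8-carbaldehyde | COc1ccc(Cc2coc3c(C=O)c(O)c(C)c(OC)c3c2=O)cc1 | target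

Total step count: 8. Longest linear sequence: 8 steps (1 to 16); the zinc reagent 14 is made in the flask within step 7.

Steps most likely to fail

Step 6 (ring expansion). The carbene may be diverted to the formyl oxygen (ylide formation and deoxygenative halogenation). The enol ether may lose its silyl group before carbene transfer. Unreacted enol ether may add to the transient chromenylium ion. The fallback uses known chemistry, sets out from 4 and rejoins the route at the target 16. Friedel–Crafts acylation of 4 with 3-(4-methoxyphenyl)propanoyl chloride (AlCl3, CH2Cl2–MeNO2, 0 °C) at the same free ring carbon should give the dihydrochalcone 2,6-dihydroxy-4-methoxy-3-[3-(4-methoxyphenyl)propanoyl]-5-methylbenzaldehyde F1. Heating F1 with N,N-dimethylformamide dimethyl acetal in toluene, followed by brief acid treatment, attaches the one-carbon unit to the ketone α-methylene. The only hydroxyl ortho to the ketone then closes the pyranone with loss of dimethylamine, the classical 3-benzylchromone annulation, and gives 16 directly.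

Step 7 (Negishi coupling). Uncatalysed 1,2-addition of the benzylic zinc reagent to the aldehyde may compete with oxidative addition and transmetalation. Wurtz-type homocoupling during zinc insertion may also starve the coupling. The fallback sets out from 12 and rejoins at 15. It is a Suzuki–Miyaura coupling of 12 with potassium trifluoro(4-methoxybenzyl)borate F2 (PdCl2(dppf), Cs2CO3, THF–H2O, 75 °C). The boron nucleophile does not add to aldehydes, and aqueous carbonate coupling of 3-halochromones is established.

Step 2 (mono-methylation). Site selectivity may be incomplete, with alkylation of the ortho hydroxyl next to the ring hydrogen or a second alkylation. The fallback sets out from 3 and rejoins at 4. Methylation of the two more reactive hydroxyls (Me2SO4 2.2 equiv, K2CO3, acetone, reflux) should give 2-hydroxy-4,6-dimethoxy-3-methylbenzaldehyde F3, in which the chelated, hindered hydroxyl between formyl and methyl stays free. BCl3 (CH2Cl2, −78 °C to rt) then cleaves only the methoxy group ortho to the formyl group through the boron chelate, leaving the para methoxy group and giving 4.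

Further compounds
F1 | step 6 | 2,6-dihydroxy-4-methoxy-3-[3-(4-methoxyphenyl)propanoyl]-5-methylbenzaldehyde | COc1ccc(CCC(=O)c2c(O)c(C=O)c(O)c(C)c2OC)cc1
F2 | step 7 | potassium trifluoro(4-methoxybenzyl)borate | [K+].COc1ccc(C[B-](F)(F)F)cc1
F3 | step 2 | 2-hydroxy-4,6-dimethoxy-3-methylbenzaldehyde | O=Cc1c(OC)cc(OC)c(C)c1O
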